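Assumptions:
- Ring locants used below: C1 = C(CH3)(side chain), C2 = CH(hydroxypropyl), C3 = alkylidene carbon, C4 and C5 = CH2, C6 = C(CH3)OH.
- The pinacol on 7 is counted as a boron protecting group, so the vinylboronic acid core has 5 non-H atoms.
- A desilylation run in the same flask is not counted as a separate step.

## Retrosynthetic overview
1. The Z-enal (C3=C) comes from ketone 18 and a β-ethoxy-α-methylvinyl anion. It is released together with the silyl groups in the last acid step.
2. The side chain comes from an sp3–sp2 Suzuki coupling of the ring CH2CH2–B unit (8) with vinyl iodide 17.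
3. The only ring is formed once, in step 5. An acyl radical closes C3–C2 (6-endo) on acyclic aldehyde 6, and the resulting tertiary C1 radical forms C1–CH2 with a vinylboronate.
4. Aldehyde 6 comes from hex-4-yn-1-ol and 4-oxopentanenitrile. A catalytic asymmetric alkenylation sets C6, which then relays to C2 and C1.
5. Iodide 17 comes from homoprenyl bromide, acetylide, ethylene oxide and TMS-acetylene. Two carboaluminations set the E-alkenes and an asymmetric alkynylation sets the carbinol.

## Route

**Step 1**
Reactants: 1 hex-4-yn-1-ol
Product: 2 tert-butyl(hex-4-yn-1-yloxy)dimethylsilane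
Conditions: TBSCl, imidazole, DMF, rt
Reagents that add atoms: TBSCl, C[Si](C)(Cl)C(C)(C)C
Why: Standard silyl protection masks the future primary alcohol through the organometallic, radical and basic steps.

**Step 2**
Reactants: 2; 3 4-oxopentanenitrile
Product: 4 (4S,5E)-9-(TBSO)-4-hydroxy-4,5-dimethylnon-5-enenitrile
Conditions: Cp2Zr(H)Cl, CH2Cl2, rt→40 °C; Me2Zn, −78 °C; then 3, Ti(OiPr)4, trans-cyclohexanediamine bis(camphorsulfonamide)-diol ligand (10 mol %), toluene, rt
Reagents that add atoms: none
Why: Syn-hydrozirconation, equilibrated so that Zr sits on the methyl-bearing carbon, fixes the E-alkene, and Zr→Zn transmetalation followed by Ti-catalysed asymmetric alkenylation of the ketone (Re-face delivery with the chosen ligand antipode) sets C6 as S.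

**Step 3**
Reactants: 4
Product: 5 (4S,5E)-9-(TBSO)-4,5-dimethyl-4-(TESO)non-5-enenitrile
Conditions: TESOTf, 2,6-lutidine, CH2Cl2, −78→0 °C
Reagents that add atoms: TESOTf, CC[Si](CC)(CC)OS(=O)(=O)C(F)(F)F
Why: Silylation of the tertiary allylic alcohol prevents lactol formation in step 4 and supplies the bulky C6–O group used for stereocontrol in step 5.

**Step 4**
Reactants: 5
Product: 6 (4S,5E)-9-(TBSO)-4,5-dimethyl-4-(TESO)non-5-enal
Conditions: DIBAL-H, toluene, −78 °C; aq. tartrate work-up
Reagents that add atoms: water, O
Why: Partial nitrile reduction stops at the aluminium imine, which hydrolyses to the aldehyde without touching the alkene or the silyl ethers.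

**Step 5 (key step)**
Reactants: 6; 7 vinylboronic acid pinacol ester
Product: 8 (2S,3S,4S)-2-[3-(TBSO)propyl]-3,4-dimethyl-3-[2-(pinacolboryl)ethyl]-4-(TESO)cyclohexan-1-one
Conditions: (n-Bu4N)4W10O32 (4 mol %), 390 nm, MeCN, rt; 6 at 0.05 M, 7 (3 equiv)
Reagents that add atoms: none
Why: Proposed new method: excited decatungstate abstracts the formyl H; the acyl radical closes 6-endo on the CH terminus of the E-alkene because 5-exo attack at the fully substituted carbon next to the quaternary carbinol is blocked; a chair transition state with the C2 chain and the C6–OTES equatorial sets C2 cis-1,3 to oxygen; the planar tertiary C1 radical, whose A-strain turns both flanking groups axial on one face, then adds through the open face (anti to OTES and to the C2 chain) to the vinylboronate, and back hydrogen-atom transfer closes the cycle; the closest known reaction types are decatungstate hydroacylation, 6-endo acyl-radical cyclisation onto trisubstituted alkenes, and Giese addition of tertiary radicals to vinylboronates.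

**Step 6**
Reactants: 9 5-bromo-2-methylpent-2-ene; 10 lithium acetylide–ethylenediamine
Product: 11 6-methylhept-5-en-1-yne
Conditions: DMSO, 10 °C→rt
Reagents that add atoms: none
Why: SN2 alkylation of the acetylide proceeds cleanly with a primary homoallylic bromide.

**Step 7**
Reactants: 11; 12 ethylene oxide
Product: 13 (3E)-4,8-dimethylnona-3,7-dien-1-ol
Conditions: Me3Al, Cp2ZrCl2 (cat.), CH2Cl2, rt; n-BuLi, −78 °C; 12, THF, −78→0 °C
Reagents that add atoms: Me3Al, C[Al](C)C
Why: Negishi syn-carboalumination fixes the E-trisubstituted alkene, and the derived alkenylalanate opens the epoxide with retention of geometry.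

**Step 8**
Reactants: 13
Product: 14 (3E)-4,8-dimethylnona-3,7-dienal
Conditions: Dess–Martin periodinane, NaHCO3, CH2Cl2, 0 °C; used at once
Reagents that add atoms: none
Why: Buffered, non-basic oxidation avoids conjugation of the β,γ-unsaturated aldehyde.

**Step 9**
Reactants: 14; 15 trimethylsilylacetylene
Product: 16 (3R,5E)-6,10-dimethylundeca-5,9-dien-1-yn-3-ol
Conditions: Me2Zn, ProPhenol (20 mol %), Ph3P=O, toluene, 4 °C; then K2CO3, MeOH (same flask)
Reagents that add atoms: none
Why: Zinc–ProPhenol catalysed asymmetric alkynylation, using the antipode that attacks the Si face, sets the side-chain carbinol as R, and the TMS group is cleaved in situ.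

**Step 10**
Reactants: 16
Product: 17 (1E,3R,5E)-1-iodo-2,6,10-trimethylundeca-1,5,9-trien-3-ol
Conditions: Me3Al (3 equiv), Cp2ZrCl2, CH2Cl2, rt; I2, THF, −30 °C
Reagents that add atoms: Me3Al, C[Al](C)C; iodine, II
Why: Negishi carboalumination of the aluminium alkoxide followed by iodinolysis puts the methyl on the internal carbon and the iodine trans to the carbinol carbon without touching the stereocentre.

**Step 11**
Reactants: 8; 17
Product: 18 (2S,3S,4S)-2-[3-(TBSO)propyl]-3-[(3E,5R,7E)-5-hydroxy-4,8,12-trimethyltrideca-3,7,11-trienyl]-3,4-dimethyl-4-(TESO)cyclohexan-1-one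
Conditions: Pd(dppf)Cl2 (5 mol %), Ag2O, K2CO3, THF, 50 °C
Reagents that add atoms: none
Why: B-alkyl Suzuki–Miyaura coupling is stereoretentive at the vinyl iodide and tolerates the free alcohol, and enolisation toward the congested C2 is slow so that centre survives.

**Step 12**
Reactants: 19 ethyl prop-1-enyl ether (E/Z)
Product: 20 (Z)-2-bromo-1-ethoxyprop-1-ene (contains some E)
Conditions: Br2, CH2Cl2, −78 °C; then Et3N, 0 °C
Reagents that add atoms: bromine, BrBr
Why: Bromination followed by amine-induced loss of HBr through the labile α-bromo ether gives the β-bromo enol ether.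

**Step 13**
Reactants: 18; 20
Product: 21 the tertiary carbinol from 1,2-addition of (Z)-2-ethoxy-1-methylvinyl to C3 of 18 (other centres as in 18; new carbinol centre unassigned and lost in step 14)
Conditions: 20, t-BuLi, Et2O, −78 °C; CeCl3; then 18, THF, −78 °C (3.5 equiv of reagent)
Reagents that add atoms: none
Why: Br–Li exchange leaves only the chelate-stabilised Z-lithio enol ether (the E isomer self-destructs by anti-elimination), and its cerium reagent adds 1,2 to the hindered ketone without enolising C2, with one equivalent consumed by the free OH.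

**Step 14**
Reactants: 21
Product: 22 isoiridogermanal
Conditions: aq. HF, MeCN, 0 °C→rt
Reagents that add atoms: water, O
Why: Acid converts the β-ethoxyallylic tertiary carbinol into the enal (vinylogous hydrolysis with 1,3-transposition), with the bulky C2 lying syn to the slim formyl CH rather than to the methyl (minimised A1,3 strain) to give the Z-alkene, while HF removes TBS and TES.

## Compound list
1 | hex-4-yn-1-ol | CC#CCCCO | starting material
2 | TBS ether of 1 | CC#CCCCO[Si](C)(C)C(C)(C)C | intermediate
3 | 4-oxopentanenitrile | CC(=O)CCC#N | starting material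
4 | (4S,5E)-hydroxy nitrile | N#CCC[C@](C)(O)/C(C)=C/CCCO[Si](C)(C)C(C)(C)C | intermediate
5 | TES ether of 4 | N#CCC[C@](C)(O[Si](CC)(CC)CC)/C(C)=C/CCCO[Si](C)(C)C(C)(C)C | intermediate
6 | (4S,5E)-aldehyde | O=CCC[C@](C)(O[Si](CC)(CC)CC)/C(C)=C/CCCO[Si](C)(C)C(C)(C)C | intermediate
7 | vinylboronic acid (pinacol-protected) | C=CB1OC(C)(C)C(C)(C)O1 | starting material
8 | (2S,3S,4S)-boronate ketone | CC1(C)OB(CC[C@@]2(C)[C@H](CCCO[Si](C)(C)C(C)(C)C)C(=O)CC[C@]2(C)O[Si](CC)(CC)CC)OC1(C)C | intermediate
9 | 5-bromo-2-methylpent-2-ene | CC(C)=CCCBr | starting material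
10 | lithium acetylide (ethylenediamine complex) | [Li]C#C | starting material
11 | 6-methylhept-5-en-1-yne | CC(C)=CCCC#C | intermediate
12 | ethylene oxide | C1CO1 | starting material
13 | (E)-homogeraniol | CC(C)=CCC/C(C)=C/CCO | intermediate
14 | (E)-homogeranial | CC(C)=CCC/C(C)=C/CC=O | intermediate
15 | trimethylsilylacetylene | C#C[Si](C)(C)C | starting material
16 | (3R,5E)-propargylic alcohol | CC(C)=CCC/C(C)=C/C[C@@H](O)C#C | intermediate
17 | (1E,3R,5E)-vinyl iodide | CC(C)=CCC/C(C)=C/C[C@@H](O)/C(C)=C/I | intermediate
18 | coupled ketone | CC(C)=CCC/C(C)=C/C[C@@H](O)/C(C)=C/CC[C@@]1(C)[C@H](CCCO[Si](C)(C)C(C)(C)C)C(=O)CC[C@]1(C)O[Si](CC)(CC)CC | intermediate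
19 | ethyl prop-1-enyl ether | CCOC=CC | starting material
20 | (Z)-2-bromo-1-ethoxyprop-1-ene | CCO/C=C(/C)Br | intermediate
21 | β-ethoxyallylic carbinol | CC(C)=CCC/C(C)=C/C[C@@H](O)/C(C)=C/CC[C@@]1(C)[C@H](CCCO[Si](C)(C)C(C)(C)C)C(O)(/C(C)=C\OCC)CC[C@]1(C)O[Si](CC)(CC)CC | intermediate
22 | isoiridogermanal | CC(C)=CCC/C(C)=C/C[C@@H](O)/C(C)=C/CC[C@@]1(C)[C@H](CCCO)/C(=C(/C)C=O)CC[C@]1(C)O | target

## Step count
Total steps: 14.
Longest linear sequence: 8 (steps 1–5, 11, 13, 14; the branch 6–10, 11, 13, 14 is also 8).

## Three steps most likely to fail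
1. **Step 5.** The risks are facial selectivity at the C1 radical, direct Giese addition of the acyl radical before it cyclises, and some 5-exo closure. Fallback: give up intermolecular capture. Build the 3-substituted 4-hydroxy-4-methylcyclohex-2-enone, then deliver the C1 methyl from C6–O through a (bromomethyl)dimethylsilyl ether. This is a 5-exo radical cyclisation that is necessarily cis to oxygen, with allylstannane trapping at C2 followed by protodesilylation.
2. **Step 2.** The risks are the ee and the rate with an α-branched alkenylzinc on a dialkyl ketone. Fallback: acylate the same alkenylzirconocene (Cu catalysis) with 3-cyanopropanoyl chloride to give the α-methyl enone. C6 is then set by catalytic asymmetric Me2Zn addition, where alkenyl and alkyl groups are easier to tell apart.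
3. **Steps 13/14.** The risks are addition to the hindered ketone and the Z/E ratio of the tetrasubstituted enal. Fallback: form the kinetic C3=C4 enol triflate and cross-couple it with a 1-ethoxyprop-1-en-2-yl stannane to give the dienol ether. Protonating the s-trans conformer at C4 then places the formyl group cis to C2.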